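All runs were computed for an exercise; scatter was added.

Early on, at 1.33 h, Thursday's flask holds more target than isomer, 34.1 % against 4.9 %, and the target later falls while the isomer climbs. We write P for target, E for isomer, and cA, cB for the charges of starting material and coupling partner.

common to all: starting material 10 mM
- Thursday's: coupling partner 8 mM; the very flask that is asked about, followed so far
- Saturday's: coupling partner 12 mM; run made earlier
- flask: coupling partner 8.00 mM; time 6.0 d

Thursday's run (percent of the starting material charged)

| time / h | target / % | isomer of the product / % |
|---|---|---|
| 1.33 | 34.1 | 4.9 |
| 2.50 | 43.0 | 28.0 |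
| 4.00 | 26.6 | 49.2 |
| 6.00 | 13.9 | 63.5 |
| 10.0 | 7.4 | 72.0 |
| 15.0 | 7.2 | 72.4 |

Saturday's run (percent of the starting material charged)

| time / d | target / % | isomer of the product / % |
|---|---|---|
| 0.167 | 28.4 | 69.4 |
| 0.500 | 8.0 | 92.1 |
| 0.833 | 7.9 | 91.9 |
| 1.25 | 7.8 | 91.7 |
| 1.67 | 8.3 | 92.7 |
| 2.50 | 8.3 | 92.5 |

(scatter of a reading: 0.5 percentage points)

- the reaction counts as stopped when no species that holds the starting material changes by six tenths of a point or more over the second half of the time

- which holds at 6.0 d: what has brought the reaction to rest, or that it has not come to rest (forward and back rates have come level / it is still moving / the coupling partner has run out first / all of the starting material has reacted)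
- target at 6.0 d, in percent of the starting material charged
- isomer of the product at 6.0 d, in percent of the starting material charged

1. Ceiling. P + E reaches 101 % on Saturday but stops at 79.6 % on Thursday. We read coupling as one coupling partner per starting material, with the coupling partner as limiting reagent, so the ceiling in Thursday's flask is cB/cA = 80.0 %.

2. Clock. In Thursday's flask, target above its last reading falls from 19 percentage points to 6.7 points between 4.00 h and 6.00 h. That reads as a relaxation half-life τ = 1.30 h.

3. Count. The asked time holds 110 such half-lives, so we expect rest, and the split remains to be reckoned.

4. Split. Thursday's last reading gives P/(P + E) = 9.05 %, hence 7.24 % target.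

5. Reforging. That share hangs on one reading. We assume a target–isomer balance that the charge does not shift, and take Saturday's 5 readings from 0.500 d on, long after τ. This gives the resting share s, target over target plus isomer: 8.04 %. We commit to 6.43 % target and 73.6 % isomer.

The forecast says the coupling partner has run out first, with 7.1 % target (6.4 % to 7.7 %) and 72.9 % isomer (72 % to 73.7 %). Its target stands higher than ours: "Thursday's own plateau deserves the most weight".

At 6.0 d Thursday's flask gives 6.15 % target and 73.8 % isomer, with 0 % of the coupling partner's charge left: the coupling partner has run out first.

    starting material + coupling partner + target → 2 target (k = 1280 M⁻² min⁻¹)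
    starting material + coupling partner → target (k = 0.00951 M⁻¹ min⁻¹)
    target ⇌ isomer of the product (K = 12.0, k = 0.00773 min⁻¹)

Thursday's flask has come to rest. Target stands at 6.15 % at 3.00 d and 6.15 % at 6.00 d. Left ten times as long, to 60.0 d, the flask gives 6.15 % target and 73.8 % isomer at 60.0 d, the same figures as at the asked time.

In a second flask with 2.0 mM of coupling partner the ceiling is 20.0 %, so s gives 1.61 % target and 18.4 % isomer. At 6.0 d that second flask gives 1.54 % target and 18.5 % isomer.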